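## Retrosynthetic overview

1. Vibsanin E ⇐ (E)-enol ester by copper-catalysed C–O coupling of an alkenyltrifluoroborate (made from a ring-A vinyl group by cross-metathesis); the two ring-A side-chain centres come from a tricyclic enone by exo vinyl-cuprate addition, α-methylenation and radical hydroacylation, with the hydrogen delivered last.
2. Tricyclic enone ⇐ ring B (2,2-dimethyltetrahydropyran) by carbonylative lactonisation of an enol triflate onto a CH2OH, conjugate reduction, MeLi addition and cyclodehydration; the ring-A ketone by allylic oxidation.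
3. Key disconnection: the ring-C bond between the methyl-bearing quaternary bridgehead carbon and its ring-C CH2 neighbour, formed by anionic oxy-Cope rearrangement of a syn-8-vinylbicyclo[3.2.1]oct-2-en-8-ol. This closes ring C and lengthens the one-carbon bridge to three carbons, so the peripheral seven-membered ring of the bicyclooctene becomes ring A (bicyclo[3.2.1]octane → bicyclo[4.3.1]decane).
4. Enabling feature: rings A and C share the C(CH3)–CH2–CH bridge, and the chain ring-A CH(2-oxopropyl)–CH(side chain)–C(CH3)–CH2–CH2–CH(ring C, bearing the pyran CMe2) is a 1,5-diene retron (C=C–C(CH3)–CH2–CH=C–O⁻) whose two end carbons were bonded to each other in the precursor.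
5. Ring order: cyclopentanone (copper hydride asymmetric reduction/alkylation) → bridged cyclohexene by palladium α'-vinylation → rings C and A together in the key step → ring B.

Key step: step 7

Assumption: the (S) ligand in step 4 is written by analogy with 3-alkylcyclopent-2-enones (if hydride goes to the other face on this substrate, the (R) ligand is used and nothing else changes); tributyl[(methoxymethoxy)methyl]stannane is taken as a purchasable reagent.

Ring letters: A = cycloheptanone, B = tetrahydropyran, C = cyclohexane. "Exo" on ring A means the face away from the three-carbon bridge of ring C.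

## Route

Step 1
Reactants: 1 prop-2-yn-1-ol
Product: 3 (Z)-3-iodo-2-methylprop-2-en-1-ol, via alkenylmagnesium alkoxide 2 (not isolated)
Conditions: MeMgBr (2.5 equiv), CuI (10 mol %), Et2O, −10 °C → rt; then I2, THF, −10 °C → rt
Reagents that add atoms: methylmagnesium bromide C[Mg]Br; iodine II
Why: Copper-catalysed anti carbomagnesiation of the propargylic alkoxide places magnesium on the terminal carbon cis to the CH2O group through a five-membered chelate, and iodinolysis with retention should give the Z vinyl iodide.

Step 2
Reactants: 3 (Z)-3-iodo-2-methylprop-2-en-1-ol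
Product: 4 (Z)-3-bromo-1-iodo-2-methylprop-1-ene
Conditions: PBr3 (0.4 equiv), Et2O, 0 °C
Reagents that add atoms: phosphorus tribromide BrP(Br)Br
Why: Bromination of a primary allylic alcohol through its phosphite ester (SN2), which leaves the vinyl iodide geometry untouched.

Step 3
Reactants: 5 3-ethoxycyclopent-2-en-1-one
Product: 7 3-[(methoxymethoxy)methyl]cyclopent-2-en-1-one, via lithium alkoxide adduct 6 (not isolated)
Conditions: Bu3SnCH2OCH2OMe, n-BuLi, THF, −78 °C; then 5, −78 °C; then 1 M HCl, 0 °C → rt
Reagents that add atoms: tributyl[(methoxymethoxy)methyl]stannane CCCC[Sn](CCCC)(CCCC)COCOC; water O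
Why: Stork–Danheiser sequence in which tin–lithium exchange gives the α-alkoxymethyllithium, 1,2-addition to the vinylogous ester gives the tertiary alkoxide, and aqueous acid hydrolyses and dehydrates it to the transposed enone; no stereocentre remains.

Step 4
Reactants: 7 3-[(methoxymethoxy)methyl]cyclopent-2-en-1-one; 4 (Z)-3-bromo-1-iodo-2-methylprop-1-ene
Product: 9 (2R,3S)-2-[(2Z)-3-iodo-2-methylprop-2-en-1-yl]-3-[(methoxymethoxy)methyl]cyclopentan-1-one, via bis(enoxy)diphenylsilane 8 (not isolated)
Conditions: CuCl (5 mol %), NaOt-Bu (5 mol %), (S)-p-tol-BINAP (5 mol %), Ph2SiH2 (0.55 equiv), toluene, 0 °C; then 4 (1.5 equiv), Bu4N[Ph3SiF2] (1.2 equiv), CH2Cl2, rt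
Reagents that add atoms: none
Why: Copper hydride-catalysed asymmetric conjugate reduction sets the β-stereocentre (C3) under ligand control, and fluoride-triggered C-alkylation of the regiodefined silyl enol ether with the allylic bromide should occur anti to the C3 substituent to give the trans-2,3-disubstituted ketone.

Step 5
Reactants: 9 (2R,3S)-2-[(2Z)-3-iodo-2-methylprop-2-en-1-yl]-3-[(methoxymethoxy)methyl]cyclopentan-1-one
Product: 10 (1R,5R,6S)-6-[(methoxymethoxy)methyl]-3-methylbicyclo[3.2.1]oct-2-en-8-one (6-substituent exo)
Conditions: Pd(PPh3)4 (10 mol %), t-BuOK (1.5 equiv), THF, 65 °C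
Reagents that add atoms: none
Why: Palladium-catalysed intramolecular α'-vinylation of the ketone (oxidative addition of zerovalent palladium into the vinyl iodide, C-bound palladium enolate, reductive elimination) bridges the two α-carbons through a six-membered ring; the tether puts both bridgehead bonds on one face, so the C3 substituent of 9, trans to the side chain in the favoured base-equilibrated C2 epimer, should end exo.

Step 6
Reactants: 10 (1R,5R,6S)-6-[(methoxymethoxy)methyl]-3-methylbicyclo[3.2.1]oct-2-en-8-one
Product: 11 (1R,5R,6S)-8-ethenyl-6-[(methoxymethoxy)methyl]-3-methylbicyclo[3.2.1]oct-2-en-8-ol (ethenyl syn to the C2=C3 bridge)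
Conditions: CH2=CHMgBr (2 equiv), THF, −78 → 0 °C
Reagents that add atoms: vinylmagnesium bromide C=C[Mg]Br
Why: Grignard 1,2-addition to the non-enolisable bridging ketone; the exo CH2OCH2OMe group shields the face over the two-carbon bridge, so the vinyl group should enter over the flat C2=C3 bridge and set the carbinol centre with vinyl syn to that alkene.

Step 7
Reactants: 11 (1R,5R,6S)-8-ethenyl-6-[(methoxymethoxy)methyl]-3-methylbicyclo[3.2.1]oct-2-en-8-ol
Product: 14 5-[(methoxymethoxy)methyl]-1-methylbicyclo[4.3.1]deca-2,7-dien-7-yl trifluoromethanesulfonate (C5 substituent cis to the C7–C9 bridge), via potassium alkoxide 12 (not isolated), via potassium dienolate 13 (not isolated)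
Conditions: KH (3 equiv), 18-crown-6 (1.5 equiv), THF, 0 °C → rt; then PhNTf2 (1.5 equiv), −78 °C → rt
Reagents that add atoms: N-phenylbis(trifluoromethanesulfonimide) O=S(=O)(N(c1ccccc1)S(=O)(=O)C(F)(F)F)C(F)(F)F
Why: The potassium alkoxide 12 undergoes an anion-accelerated [3,3] sigmatropic (oxy-Cope) shift in which the vinyl terminus bonds to the methyl-bearing alkene carbon C3 while the allylic C1–C8 bond breaks, and the resulting enolate 13 is sulfonylated on oxygen. The closest known reaction type is the alkoxide-accelerated oxy-Cope ring expansion of syn-7-vinylnorborn-2-en-7-ols and related bridged 1,5-dien-3-olates. Ring C is closed by the sigmatropic bond formation itself through the boat-shaped six-membered transition state that the bicycle enforces, whereas ring A is not closed but is the peripheral seven-membered ring of the bicyclooctene, set free as the one-carbon bridge becomes a three-carbon bridge. The quaternary stereocentre is set by topology, since the new bridge can only span C3 and the retained bridgehead C5 on one face, so its configuration follows from C5 and hence from the stereocentre made in step 4. The step needs the [3,3] path to win over alkoxide fragmentation or a [1,3] shift, which the syn arrangement of vinyl group and C2=C3 bond from step 6 secures. It also needs a single enolate regioisomer, which is guaranteed because the other α-carbon is a bridgehead.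

Step 8
Reactants: 14 5-[(methoxymethoxy)methyl]-1-methylbicyclo[4.3.1]deca-2,7-dien-7-yl trifluoromethanesulfonate
Product: 15 5-(hydroxymethyl)-1-methylbicyclo[4.3.1]deca-2,7-dien-7-yl trifluoromethanesulfonate
Conditions: ZnBr2 (1.5 equiv), n-PrSH (3 equiv), CH2Cl2, 0 °C → rt
Reagents that add atoms: none
Why: Lewis acid/thiol cleavage of the methoxymethyl ether (acetal exchange to sulfur) under conditions that should leave the enol triflate and the alkene untouched; no stereocentre is affected.

Step 9
Reactants: 15 5-(hydroxymethyl)-1-methylbicyclo[4.3.1]deca-2,7-dien-7-yl trifluoromethanesulfonate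
Product: 16 tricyclic α-alkylidene δ-lactone (1-methylbicyclo[4.3.1]deca-2,7-diene-7-carboxylic acid lactonised onto the 5-CH2OH)
Conditions: Pd(OAc)2 (10 mol %), dppp (10 mol %), CO (1 atm), Et3N (2 equiv), DMF, 70 °C
Reagents that add atoms: carbon monoxide [C-]#[O+]
Why: Palladium-catalysed carbonylative lactonisation (oxidative addition into the enol triflate, CO insertion, capture of the acylpalladium by the primary alcohol) closes the six-membered lactone that becomes ring B; no stereocentre is formed.

Step 10
Reactants: 16 tricyclic α-alkylidene δ-lactone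
Product: 17 cis-fused saturated δ-lactone (16 with C7=C8 reduced; H-7 cis to H-6)
Conditions: [(Ph3P)CuH]6 (0.5 equiv), H2O (3 equiv), toluene/THF, rt
Reagents that add atoms: none
Why: Copper hydride conjugate reduction of the unsaturated lactone leaves the isolated ring-A alkene alone, and the new ring-fusion stereocentre is set on protonation of the copper enolate, where only the cis fusion is geometrically possible because the lactone already spans this carbon and the axially attached ring-A carbon next to it.

Step 11
Reactants: 17 cis-fused saturated δ-lactone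
Product: 18 2-[5-(hydroxymethyl)-1-methylbicyclo[4.3.1]dec-2-en-7-yl]propan-2-ol
Conditions: MeLi (4 equiv), THF, −78 → 0 °C
Reagents that add atoms: methyllithium [Li]C
Why: Double addition of methyllithium to the lactone (through the methyl ketone) gives the tertiary carbinol and frees the primary alcohol without touching the existing stereocentres.

Step 12
Reactants: 18 2-[5-(hydroxymethyl)-1-methylbicyclo[4.3.1]dec-2-en-7-yl]propan-2-ol
Product: 19 tricyclic ether (rings A, B and C of vibsanin E with a ring-A C=C; no ketone, no side chains)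
Conditions: TsOH·H2O (10 mol %), CH2Cl2, rt
Reagents that add atoms: none
Why: Acid-catalysed cyclodehydration (SN1 etherification) in which the tertiary cation is captured by the primary hydroxyl to give the 2,2-dimethyltetrahydropyran; the ring-fusion centre is retained because only the cis-fused ether can close, and any alkene from E1 loss re-enters through the same cation.

Step 13
Reactants: 19 tricyclic ether
Product: 20 tricyclic enone (vibsanin E core with the ring-A C=C conjugated to the ketone; no side chains)
Conditions: Rh2(C6H10NO)4 (dirhodium tetracaprolactamate, 1 mol %), t-BuOOH (5 equiv), K2CO3 (0.5 equiv), CH2Cl2, rt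
Reagents that add atoms: tert-butyl hydroperoxide CC(C)(C)OO
Why: Allylic C–H oxidation by tert-butylperoxyl radicals, regioselective because the only allylic hydrogens are on the ring-A CH2 (the other allylic carbon is quaternary) and the allyl radical should be trapped at that less hindered end; no stereocentre is formed.

Step 14
Reactants: 20 tricyclic enone
Product: 22 β-vinyl α-(dimethylaminomethyl) ketone (both groups exo), via bromomagnesium enolate 21 (not isolated)
Conditions: CH2=CHMgBr (3 equiv), CuI (1.5 equiv), THF, −40 °C; then 20, −78 → −40 °C; then Me2N=CH2+ I− (3 equiv), −78 °C → rt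
Reagents that add atoms: vinylmagnesium bromide C=C[Mg]Br; dimethylmethyleneiminium iodide (Eschenmoser's salt) C=[N+](C)C.[I-]
Why: Conjugate addition of the magnesium divinylcuprate from the exo face of ring A (the endo face is screened by the three-carbon bridge of ring C) sets the β-stereocentre, and Mannich trapping of the regiodefined enolate gives the amino ketone whose α-centre is removed again in step 15.

Step 15
Reactants: 22 β-vinyl α-(dimethylaminomethyl) ketone
Product: 24 β-vinyl α-methylene ketone, via trimethylammonium iodide 23 (not isolated)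
Conditions: MeI (10 equiv), CH2Cl2, rt; then aq. NaHCO3, rt
Reagents that add atoms: none
Why: N-Quaternisation followed by base-induced E1cB loss of trimethylamine (Mannich-base elimination) gives the exocyclic enone under conditions mild enough to keep the neighbouring vinyl-bearing centre.

Step 16
Reactants: 24 β-vinyl α-methylene ketone
Product: 25 vinyl diketone (vibsanin E with CH=CH2 in place of the enol ester; 2-oxopropyl endo, trans to vinyl)
Conditions: CH3CHO (10 equiv), (n-Bu4N)4[W10O32] (4 mol %), MeCN, 390 nm LED, rt
Reagents that add atoms: acetaldehyde CC=O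
Why: Decatungstate-photocatalysed hydroacylation (radical Giese-type addition) in which the acetyl radical adds to the exocyclic methylene and the planar α-keto radical should take its hydrogen back from the bulky reduced polyoxometalate on the open exo face, leaving the 2-oxopropyl group endo and trans to the vinyl group.

Step 17
Reactants: 25 vinyl diketone
Product: 26 (E)-alkenyl pinacol boronate of 25
Conditions: vinylboronic acid pinacol ester (5 equiv), second-generation Grubbs catalyst RuCl2(=CHPh)(PCy3)(H2IMes) (10 mol %), CH2Cl2, 40 °C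
Reagents that add atoms: 4,4,5,5-tetramethyl-2-vinyl-1,3,2-dioxaborolane C=CB1OC(C)(C)C(C)(C)O1
Why: Olefin cross-metathesis of the terminal vinyl group with the vinyl boronate, in which the bulky boryl group should place itself trans and give the E alkene.

Step 18
Reactants: 26 (E)-alkenyl pinacol boronate
Product: 27 potassium (E)-alkenyltrifluoroborate
Conditions: KHF2 (4 equiv, aq.), MeOH, rt
Reagents that add atoms: potassium hydrogen difluoride [K+].[F-].F
Why: Fluoride exchange at boron converts the pinacol ester into the trifluoroborate salt with retention of the alkene geometry.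

Step 19
Reactants: 27 potassium (E)-alkenyltrifluoroborate
Product: 28 vibsanin E
Conditions: 3-methylbut-2-enoic acid (2 equiv), CuBr (10 mol %), DMAP (20 mol %), 4 Å molecular sieves, O2 (1 atm), MeCN, 60 °C
Reagents that add atoms: 3-methylbut-2-enoic acid CC(C)=CC(=O)O
Why: Copper-catalysed oxidative C–O coupling (Chan–Lam type) of the alkenyltrifluoroborate with the carboxylic acid should form the enol ester with retention of the E geometry.

## Compound list

1 | prop-2-yn-1-ol | C#CCO | starting material
2 | (Z)-[3-(bromomagnesiooxy)-2-methylprop-1-en-1-yl]magnesium bromide | Br[Mg]OC/C(C)=C\[Mg]Br | intermediate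
3 | (Z)-3-iodo-2-methylprop-2-en-1-ol | OC/C(C)=C\I | intermediate
4 | (Z)-3-bromo-1-iodo-2-methylprop-1-ene | BrC/C(C)=C\I | intermediate
5 | 3-ethoxycyclopent-2-en-1-one | CCOC1=CC(=O)CC1 | starting material
6 | lithium 3-ethoxy-1-[(methoxymethoxy)methyl]cyclopent-2-en-1-olate (racemic) | [Li+].[O-]C1(COCOC)C=C(OCC)CC1 | intermediate
7 | 3-[(methoxymethoxy)methyl]cyclopent-2-en-1-one | COCOCC1=CC(=O)CC1 | intermediate
8 | bis{[(3S)-3-[(methoxymethoxy)methyl]cyclopent-1-en-1-yl]oxy}diphenylsilane | COCOC[C@H]1CCC(O[Si](c2ccccc2)(c2ccccc2)OC2=C[C@@H](COCOC)CC2)=C1 | intermediate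
9 | (2R,3S)-2-[(2Z)-3-iodo-2-methylprop-2-en-1-yl]-3-[(methoxymethoxy)methyl]cyclopentan-1-one | COCOC[C@H]1CCC(=O)[C@@H]1C/C(C)=C\I | intermediate
10 | (1R,5R,6S)-6-[(methoxymethoxy)methyl]-3-methylbicyclo[3.2.1]oct-2-en-8-one (6-exo) | COCOC[C@H]1C[C@@H]2C=C(C)C[C@H]1C2=O | intermediate
11 | (1R,5R,6S)-8-ethenyl-6-[(methoxymethoxy)methyl]-3-methylbicyclo[3.2.1]oct-2-en-8-ol (ethenyl syn to C2=C3) | COCOC[C@H]1C[C@@H]2C=C(C)C[C@H]1[C@@]2(O)C=C | intermediate
12 | potassium 8-olate of 11 | COCOC[C@H]1C[C@@H]2C=C(C)C[C@H]1[C@@]2([O-])C=C.[K+] | intermediate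
13 | potassium 5-[(methoxymethoxy)methyl]-1-methylbicyclo[4.3.1]deca-2,7-dien-7-olate | COCOC[C@H]1CC=C[C@@]2(C)CC=C([O-])[C@@H]1C2.[K+] | intermediate
14 | 5-[(methoxymethoxy)methyl]-1-methylbicyclo[4.3.1]deca-2,7-dien-7-yl trifluoromethanesulfonate | COCOC[C@H]1CC=C[C@@]2(C)CC=C(OS(=O)(=O)C(F)(F)F)[C@@H]1C2 | intermediate
15 | 5-(hydroxymethyl)-1-methylbicyclo[4.3.1]deca-2,7-dien-7-yl trifluoromethanesulfonate | OC[C@H]1CC=C[C@@]2(C)CC=C(OS(=O)(=O)C(F)(F)F)[C@@H]1C2 | intermediate
16 | tricyclic α-alkylidene δ-lactone | O=C1OC[C@H]2CC=C[C@@]3(C)CC=C1[C@@H]2C3 | intermediate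
17 | cis-fused saturated δ-lactone | O=C1OC[C@H]2CC=C[C@@]3(C)CC[C@@H]1[C@@H]2C3 | intermediate
18 | 2-[5-(hydroxymethyl)-1-methylbicyclo[4.3.1]dec-2-en-7-yl]propan-2-ol | OC[C@H]1CC=C[C@@]2(C)CC[C@@H](C(C)(C)O)[C@@H]1C2 | intermediate
19 | tricyclic ether (rings A, B, C; ring-A alkene) | C1[C@@H]2COC(C)(C)[C@@H]3CC[C@@](C)(C[C@@H]32)C=C1 | intermediate
20 | tricyclic enone | O=C1[C@@H]2COC(C)(C)[C@@H]3CC[C@@](C)(C[C@@H]32)C=C1 | intermediate
21 | bromomagnesium enolate of the β-vinyl ketone | C1=C(O[Mg]Br)[C@@H]2COC(C)(C)[C@@H]3CC[C@@](C)(C[C@@H]32)[C@H]1C=C | intermediate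
22 | β-vinyl α-(dimethylaminomethyl) ketone (both exo) | CN(C)C[C@H]1C(=O)[C@@H]2COC(C)(C)[C@@H]3CC[C@@](C)(C[C@@H]32)[C@H]1C=C | intermediate
23 | trimethylammonium iodide of 22 | C[N+](C)(C)C[C@H]1C(=O)[C@@H]2COC(C)(C)[C@@H]3CC[C@@](C)(C[C@@H]32)[C@H]1C=C.[I-] | intermediate
24 | β-vinyl α-methylene ketone | C=C1C(=O)[C@@H]2COC(C)(C)[C@@H]3CC[C@@](C)(C[C@@H]32)[C@H]1C=C | intermediate
25 | vinyl diketone | CC(=O)C[C@@H]1C(=O)[C@@H]2COC(C)(C)[C@@H]3CC[C@@](C)(C[C@@H]32)[C@H]1C=C | intermediate
26 | (E)-alkenyl pinacol boronate | CC(=O)C[C@@H]1C(=O)[C@@H]2COC(C)(C)[C@@H]3CC[C@@](C)(C[C@@H]32)[C@H]1/C=C/B1OC(C)(C)C(C)(C)O1 | intermediate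
27 | potassium (E)-alkenyltrifluoroborate | CC(=O)C[C@@H]1C(=O)[C@@H]2COC(C)(C)[C@@H]3CC[C@@](C)(C[C@@H]32)[C@H]1/C=C/[B-](F)(F)F.[K+] | intermediate
28 | vibsanin E | CC(=O)C[C@@H]1C(=O)[C@@H]2COC(C)(C)[C@@H]3CC[C@@](C)(C[C@@H]32)[C@H]1/C=C/OC(=O)C=C(C)C | target

## Step count and risks

Total step count: 19. Longest linear sequence: 18 steps (steps 1, 2 and 4 to 19).

The three steps most likely to fail:

Step 16. The hydrogen atom may be returned to the planar α-keto radical with too little facial discrimination, or the exocyclic enone may oligomerise before the acetyl radical adds. The fallback sets out from 20 and comes back at 25, with the carbon substituent installed first and a proton delivered last. Iodination of 20 (I2, pyridine, CH2Cl2) should give the 2-iodoenone F4. Stille coupling with allyltributylstannane (Pd2(dba)3, AsPh3, CuI, NMP) should give the 2-allyl enone F5, and Wacker oxidation (PdCl2, CuCl, O2, DMF/H2O) the 2-(2-oxopropyl) enone F6. Addition of (CH2=CH)2CuMgBr from the exo face gives the bromomagnesium enolate F7, which is protonated at −78 °C with acetic acid from the same open face to give 25.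

Step 5. Proto-deiodination of the vinylpalladium intermediate or base-induced degradation may outrun closure of the strained bridged ketone. The fallback sets out from 9 and comes back at 10, with a radical ring closure in place of the organopalladium one. Kinetic enolisation of 9 at the unsubstituted α'-carbon (LDA, TBSCl, THF, −78 °C) gives the tert-butyldimethylsilyl enol ether F1. Bu3SnH/AIBN (benzene, 80 °C) generates the vinyl radical, which should close onto the unsubstituted enol-ether carbon (6-endo, giving an α-silyloxy radical) to the bridged silyl ether F2. Bu4NF gives the bridge alcohol F3, and Dess–Martin oxidation returns 10.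

Step 19. Protodeboronation or oxidative homocoupling of the hindered alkenylboron species may be faster than C–O bond formation. The fallback sets out from 25 and comes back at 28, by classical enol acylation. Aldehyde-selective Wacker oxidation of the vinyl group (PdCl2(PhCN)2, CuCl2, AgNO2, O2, t-BuOH/MeNO2) should give the aldehyde F8. Treatment with 3-methylbut-2-enoic anhydride, Et3N and DMAP acylates the aldehyde enolate on oxygen, and the E enol ester 28 is separated from its Z isomer.

Further compounds
F1 | step 5 | tert-butyldimethylsilyl enol ether of 9 (C1=C5 enol ether) | COCOC[C@H]1CC=C(O[Si](C)(C)C(C)(C)C)[C@@H]1C/C(C)=C\I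
F2 | step 5 | 8-(tert-butyldimethylsilyloxy)-6-[(methoxymethoxy)methyl]-3-methylbicyclo[3.2.1]oct-2-ene (C8 epimers) | COCOC[C@H]1C[C@@H]2C=C(C)C[C@H]1C2O[Si](C)(C)C(C)(C)C
F3 | step 5 | 6-[(methoxymethoxy)methyl]-3-methylbicyclo[3.2.1]oct-2-en-8-ol (C8 epimers) | COCOC[C@H]1C[C@@H]2C=C(C)C[C@H]1C2O
F4 | step 16 | 2-iodoenone of 20 | O=C1[C@@H]2COC(C)(C)[C@@H]3CC[C@@](C)(C[C@@H]32)C=C1I
F5 | step 16 | 2-allyl enone | O=C1[C@@H]2COC(C)(C)[C@@H]3CC[C@@](C)(C[C@@H]32)C=C1CC=C
F6 | step 16 | 2-(2-oxopropyl) enone | O=C1[C@@H]2COC(C)(C)[C@@H]3CC[C@@](C)(C[C@@H]32)C=C1CC(C)=O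
F7 | step 16 | bromomagnesium enolate of 25 | CC(=O)CC1=C(O[Mg]Br)[C@@H]2COC(C)(C)[C@@H]3CC[C@@](C)(C[C@@H]32)[C@H]1C=C
F8 | step 19 | aldehyde (25 with CH2CHO in place of CH=CH2) | CC(=O)C[C@@H]1C(=O)[C@@H]2COC(C)(C)[C@@H]3CC[C@@](C)(C[C@@H]32)[C@H]1CC=O
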